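**Retrosynthetic overview**

1. The target is the bis-hydroxymethyl form of a (1S,2S,3S)-1-aryltetralin-2,3-diester, which comes from a 1-aryl-1-hydroxytetralin diester by benzylic deoxygenation and release of the catechol.
2. The strategy rests on ring B (C1, C2, C3, C4, C4a, C8a). Its diaryl carbon C1 (peri to the C8 oxygen) and its C4 methylene are the ends of a hydroxy-o-quinodimethane C1=C8a–C4a=C4, photogenerated from a 2-methylbenzophenone. The trans C2/C3 hydroxymethyl pair is an E-fumarate carrying lactate auxiliaries, so ring B is cut at C1–C2 and C3–C4.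
3. The benzophenone comes from 3,4,5-trimethoxyphenyllithium and a ring A aldehyde, followed by oxidation. The aldehyde comes from C2-symmetric 3,4,5-trimethoxytoluene by formylation, chelation-directed double demethylation and diphenylmethylene ketal formation.
4. Ring order: ring A and the trimethoxyphenyl ring are bought intact, the dioxole is fused on as temporary catechol protection, the two arenes are joined at the future C1, and ring B is closed last by the [4+2].

Key step: step 7

Remark on numbering: tetralin numbering of the target is used throughout (C1 aryl carbon, C2 and C3 ester or hydroxymethyl carbons, C4 methylene, C6 methoxy, C7 and C8 oxygens).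

Assumption: hydroxy-o-quinodimethanes are taken to add to the fumarate of an (S)-2-hydroxy ester on the face that leads to the (2R,3R) diester (hydrogen-bonded endo model), so the (R)-lactate auxiliary is chosen to reach (2S,3S).

**Route**

Step 1
Reactants: 1 3,4,5-trimethoxytoluene
Product: 3 2,3,4-trimethoxy-6-methylbenzaldehyde, via aryl iminium chloride 2 (not isolated)
Conditions: POCl3, DMF, 0 °C to 80 °C; then ice-water
Reagents that add atoms: N,N-dimethylformamide CN(C)C=O (formyl carbon); water O (carbonyl oxygen)
Why: Vilsmeier–Haack formylation, in which the chloroiminium electrophile can only attack the two symmetry-equivalent free positions (each ortho to methyl and ortho/para to methoxy), so a single regioisomer should form.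

Step 2
Reactants: 3 2,3,4-trimethoxy-6-methylbenzaldehyde
Product: 4 2,3-dihydroxy-4-methoxy-6-methylbenzaldehyde
Conditions: BCl3 (3 equiv), CH2Cl2, 0 °C to rt; then H2O
Reagents that add atoms: none
Why: Chelation-directed Lewis-acid ether cleavage, in which BCl3 held by the formyl oxygen dealkylates the adjacent C2 methoxy and the resulting aryloxyborane reaches the neighbouring C3 methoxy to close a five-membered catechol borate, leaving the remote C4 methoxy untouched.

Step 3
Reactants: 4 2,3-dihydroxy-4-methoxy-6-methylbenzaldehyde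
Product: 5 7-methoxy-5-methyl-2,2-diphenyl-1,3-benzodioxole-4-carbaldehyde
Conditions: Ph2CCl2 (1.5 equiv), Ph2O, 175 °C, N2 sweep
Reagents that add atoms: dichlorodiphenylmethane ClC(Cl)(c1ccccc1)c1ccccc1
Why: Ketalisation of a catechol with a gem-dichloride (double O-alkylation through the chlorodiphenylmethyl cation, driven by loss of HCl) should give the 2,2-diphenylbenzodioxole, a protecting group with no hydrogen on the carbon next to oxygen.

Step 4
Reactants: 5 7-methoxy-5-methyl-2,2-diphenyl-1,3-benzodioxole-4-carbaldehyde; 6 5-bromo-1,2,3-trimethoxybenzene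
Product: 8 (7-methoxy-5-methyl-2,2-diphenyl-1,3-benzodioxol-4-yl)(3,4,5-trimethoxyphenyl)methanol (racemic), via 3,4,5-trimethoxyphenyllithium 7 (not isolated)
Conditions: 6, n-BuLi, THF, −78 °C; then 5, −78 °C to 0 °C; then H2O
Reagents that add atoms: none
Why: Bromine–lithium exchange followed by 1,2-addition of the aryllithium to the non-enolisable aldehyde joins the two arenes at the future C1, and the racemic carbinol centre is removed in the next step.

Step 5
Reactants: 8 (7-methoxy-5-methyl-2,2-diphenyl-1,3-benzodioxol-4-yl)(3,4,5-trimethoxyphenyl)methanol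
Product: 9 (7-methoxy-5-methyl-2,2-diphenyl-1,3-benzodioxol-4-yl)(3,4,5-trimethoxyphenyl)methanone
Conditions: MnO2 (excess), CH2Cl2, reflux
Reagents that add atoms: none
Why: MnO2 oxidation of a doubly benzylic secondary alcohol should give the diaryl ketone, with the aryl ethers and the ketal inert.

Step 6
Reactants: 10 fumaryl chloride; 11 methyl (R)-lactate (2.2 equiv)
Product: 12 bis[(2R)-1-methoxy-1-oxopropan-2-yl] (E)-but-2-enedioate
Conditions: pyridine (2.5 equiv), CH2Cl2, 0 °C to rt
Reagents that add atoms: none
Why: Pyridine-mediated O-acylation (Einhorn conditions) of the secondary hydroxyl by both acid chloride groups, which does not touch the lactate stereocentre and keeps the E geometry of the alkene.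

Step 7
Reactants: 9 (7-methoxy-5-methyl-2,2-diphenyl-1,3-benzodioxol-4-yl)(3,4,5-trimethoxyphenyl)methanone; 12 bis[(2R)-1-methoxy-1-oxopropan-2-yl] (E)-but-2-enedioate
Product: 14 bis[(2R)-1-methoxy-1-oxopropan-2-yl] (7S,8R,9S)-9-hydroxy-4-methoxy-2,2-diphenyl-9-(3,4,5-trimethoxyphenyl)-6,7,8,9-tetrahydronaphtho[1,2-d][1,3]dioxole-7,8-dicarboxylate, via photodienol 13 (not isolated)
Conditions: hν (365 nm LED), 9 and 12 equimolar, degassed toluene (0.05 M), rt, argon
Reagents that add atoms: none
Why: Excitation of ketone 9 gives the n,π* triplet, which takes a hydrogen from the ortho methyl through a six-membered transition state and relaxes to dienol 13 with the hydroxyl turned toward the dioxole oxygen and the aryl toward the new methylene, the isomer that cannot revert by a 1,5-hydrogen shift and so lives long enough to be trapped; dienol that escapes trapping only returns to 9 and is excited again, so one equivalent of 12 is enough and irradiation is continued until 9 is consumed. It should add to fumarate 12 in a concerted suprafacial [4+2]; the closest known reactions are the photoenolization/Diels–Alder reaction of 2-methylbenzophenones with fumarates and the hydrogen-bond-directed addition of hydroxy-o-quinodimethanes to lactate or mandelate fumarates. Ring B, a six-membered carbocycle, is closed by this intermolecular cycloaddition, which forms C1–C2 and C3–C4 and restores the aromaticity of ring A. C2 and C3 come out trans because the E geometry of the fumarate is kept, and their absolute sense is set by the (R)-lactate groups: the ester next to the carbinol carbon lies endo, hydrogen-bonded to the dienol hydroxyl, and the diene takes the fumarate face on which the lactate ester carbonyl sits; the same endo contact puts the C1 hydroxyl cis to the C2 ester (tetralin descriptors 1S,2R,3S), a centre that step 8 erases. The only selectivity needed is therefore the π-face choice on the C2-symmetric dienophile (its two ends are equivalent, so there is no regiochemical issue), and the two lactate stereocentres secure it. The ketal protects the photochemistry, since it leaves no phenolic OH to quench the excited ketone and no O–CH hydrogen to compete with the methyl in hydrogen abstraction.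

Step 8
Reactants: 14 bis[(2R)-1-methoxy-1-oxopropan-2-yl] (7S,8R,9S)-9-hydroxy-4-methoxy-2,2-diphenyl-9-(3,4,5-trimethoxyphenyl)-6,7,8,9-tetrahydronaphtho[1,2-d][1,3]dioxole-7,8-dicarboxylate
Product: 17 bis[(2R)-1-methoxy-1-oxopropan-2-yl] (1S,2S,3S)-7,8-dihydroxy-6-methoxy-1-(3,4,5-trimethoxyphenyl)-1,2,3,4-tetrahydronaphthalene-2,3-dicarboxylate, via diaryl cation 15 (not isolated), via deoxygenated ketal 16 (not isolated)
Conditions: Et3SiH (10 equiv), TFA (10 equiv), CH2Cl2, −20 °C; then TFA–CH2Cl2 1:2, 0 °C to rt, argon
Reagents that add atoms: none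
Why: Ionic hydrogenation (ionisation by TFA, hydride transfer from Et3SiH) in which either C1 epimer gives the same doubly aryl-stabilised cation, A(1,2) strain with the C1 aryl puts the C2 ester pseudoaxial so that hydride should enter anti to it and set (1S) with the aryl cis to the C2 ester, and the same acid and silane then open the diphenylmethylene ketal through its oxocarbenium ion and reduce it to diphenylmethane.

Step 9
Reactants: 17 bis[(2R)-1-methoxy-1-oxopropan-2-yl] (1S,2S,3S)-7,8-dihydroxy-6-methoxy-1-(3,4,5-trimethoxyphenyl)-1,2,3,4-tetrahydronaphthalene-2,3-dicarboxylate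
Product: 18 (1S,2S,3S)-2,3-bis(hydroxymethyl)-6-methoxy-1-(3,4,5-trimethoxyphenyl)-1,2,3,4-tetrahydronaphthalene-7,8-diol (CNP0188980.2)
Conditions: LiAlH4 (8 equiv), THF, 0 °C to rt, argon; then EtOAc, degassed 1 M HCl, 0 °C
Reagents that add atoms: none
Why: LiAlH4 reduction of esters to primary alcohols, in which hydride cleaves both ring acyl–oxygen bonds to give the C2 and C3 hydroxymethyl groups and reduces the released lactate to propane-1,2-diol, fast enough at 0 °C that the C2 and C3 centres should not epimerise.

**Compound list**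

1 | 3,4,5-trimethoxytoluene | COc1cc(C)cc(OC)c1OC | starting material
2 | N-[(2,3,4-trimethoxy-6-methylphenyl)methylidene]-N-methylmethanaminium chloride | COc1cc(C)c(C=[N+](C)C)c(OC)c1OC.[Cl-] | intermediate
3 | 2,3,4-trimethoxy-6-methylbenzaldehyde | COc1cc(C)c(C=O)c(OC)c1OC | intermediate
4 | 2,3-dihydroxy-4-methoxy-6-methylbenzaldehyde | COc1cc(C)c(C=O)c(O)c1O | intermediate
5 | 7-methoxy-5-methyl-2,2-diphenyl-1,3-benzodioxole-4-carbaldehyde | COc1cc(C)c(C=O)c2OC(c3ccccc3)(c3ccccc3)Oc12 | intermediate
6 | 5-bromo-1,2,3-trimethoxybenzene | COc1cc(Br)cc(OC)c1OC | starting material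
7 | 3,4,5-trimethoxyphenyllithium | [Li]c1cc(OC)c(OC)c(OC)c1 | intermediate
8 | (7-methoxy-5-methyl-2,2-diphenyl-1,3-benzodioxol-4-yl)(3,4,5-trimethoxyphenyl)methanol (racemic) | COc1cc(C)c(C(O)c2cc(OC)c(OC)c(OC)c2)c2OC(c3ccccc3)(c3ccccc3)Oc12 | intermediate
9 | (7-methoxy-5-methyl-2,2-diphenyl-1,3-benzodioxol-4-yl)(3,4,5-trimethoxyphenyl)methanone | COc1cc(C)c(C(=O)c2cc(OC)c(OC)c(OC)c2)c2OC(c3ccccc3)(c3ccccc3)Oc12 | intermediate
10 | fumaryl chloride | O=C(Cl)/C=C/C(=O)Cl | starting material
11 | methyl (R)-lactate | C[C@@H](O)C(=O)OC | starting material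
12 | bis[(2R)-1-methoxy-1-oxopropan-2-yl] (E)-but-2-enedioate | COC(=O)[C@@H](C)OC(=O)/C=C/C(=O)O[C@H](C)C(=O)OC | intermediate
13 | [7-methoxy-5-methylidene-2,2-diphenyl-1,3-benzodioxol-4(5H)-ylidene](3,4,5-trimethoxyphenyl)methanol, hydroxyl on the dioxole side (photodienol) | C=C1C=C(OC)C2=C(OC(c3ccccc3)(c3ccccc3)O2)/C1=C(\O)c1cc(OC)c(OC)c(OC)c1 | intermediate
14 | bis[(2R)-1-methoxy-1-oxopropan-2-yl] (7S,8R,9S)-9-hydroxy-4-methoxy-2,2-diphenyl-9-(3,4,5-trimethoxyphenyl)-6,7,8,9-tetrahydronaphtho[1,2-d][1,3]dioxole-7,8-dicarboxylate (tetralin descriptors 1S,2R,3S; C1 hydroxyl cis to the C2 ester, C2 and C3 esters trans) | COc1cc2c(c3OC(c4ccccc4)(c4ccccc4)Oc13)[C@@](O)(c1cc(OC)c(OC)c(OC)c1)[C@H](C(=O)O[C@H](C)C(=O)OC)[C@@H](C(=O)O[C@H](C)C(=O)OC)C2 | intermediate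
15 | C1 diarylmethyl cation derived from 14 (C2 and C3 unchanged), trifluoroacetate | COc1cc2c(c3OC(c4ccccc4)(c4ccccc4)Oc13)[C+](c1cc(OC)c(OC)c(OC)c1)[C@H](C(=O)O[C@H](C)C(=O)OC)[C@@H](C(=O)O[C@H](C)C(=O)OC)C2.[O-]C(=O)C(F)(F)F | intermediate
16 | bis[(2R)-1-methoxy-1-oxopropan-2-yl] (7S,8S,9S)-4-methoxy-2,2-diphenyl-9-(3,4,5-trimethoxyphenyl)-6,7,8,9-tetrahydronaphtho[1,2-d][1,3]dioxole-7,8-dicarboxylate | COc1cc2c(c3OC(c4ccccc4)(c4ccccc4)Oc13)[C@H](c1cc(OC)c(OC)c(OC)c1)[C@H](C(=O)O[C@H](C)C(=O)OC)[C@@H](C(=O)O[C@H](C)C(=O)OC)C2 | intermediate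
17 | bis[(2R)-1-methoxy-1-oxopropan-2-yl] (1S,2S,3S)-7,8-dihydroxy-6-methoxy-1-(3,4,5-trimethoxyphenyl)-1,2,3,4-tetrahydronaphthalene-2,3-dicarboxylate | COc1cc2c(c(O)c1O)[C@H](c1cc(OC)c(OC)c(OC)c1)[C@H](C(=O)O[C@H](C)C(=O)OC)[C@@H](C(=O)O[C@H](C)C(=O)OC)C2 | intermediate
18 | (1S,2S,3S)-2,3-bis(hydroxymethyl)-6-methoxy-1-(3,4,5-trimethoxyphenyl)-1,2,3,4-tetrahydronaphthalene-7,8-diol | COc1cc2c(c(O)c1O)[C@H](c1cc(OC)c(OC)c(OC)c1)[C@H](CO)[C@@H](CO)C2 | target

**Step count**

Total steps: 9. Longest linear sequence: 8 steps (steps 1 to 5, then 7 to 9, from 3,4,5-trimethoxytoluene); step 6 is a one-step side branch.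

**Steps most likely to fail**

Step 7. The excited electron-rich ketone may decay, or the dienol may revert, faster than the fumarate traps it, so that conversion stalls. Triplet energy transfer may also isomerise the fumarate to the maleate and so erode the trans C2/C3 relationship. The fallback separates the photochemical event from the cycloaddition. Setting out from 9, irradiation (365 nm) in benzene saturated with SO2 should trap dienol 13 as it forms, giving the cyclic hydroxy sulfone 1-hydroxy-5-methoxy-6,7-(diphenylmethylenedioxy)-1-(3,4,5-trimethoxyphenyl)-1,3-dihydro-2-benzothiophene 2,2-dioxide F1 (racemic). Heating F1 with 12 in toluene at 80 to 110 °C in the dark under an argon sweep should expel SO2 by cheletropic cycloreversion and regenerate 13 thermally, which adds to 12 under the same auxiliary control and rejoins the route at 14.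

Step 8. Hydride may be delivered to the cation on the face syn to the C2 ester, giving the C1 epimer. The cation may also lose the C2 proton to form the C1=C2 alkene, which erases C2. The fallback avoids a free cation. Setting out from 14 (the C1 epimer with hydroxyl cis to the C2 ester, purified), H2 over Pd/C in EtOAc–AcOH should replace the benzylic C–O bond with inversion on the metal surface, placing hydrogen trans to the C2 ester. The same operation hydrogenolyses the diphenylmethylene ketal to diphenylmethane, so the sequence returns directly at 17; this fallback makes no new compound (F0).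

Step 9. Aluminium catecholates may precipitate and stall the reduction, prolonged exposure to basic alkoxides may epimerise C2, and the electron-rich catechol may oxidise in air during work-up. The fallback protects, reduces and deprotects. Setting out from 17, TBSOTf and 2,6-lutidine in CH2Cl2 should give bis[(2R)-1-methoxy-1-oxopropan-2-yl] (1S,2S,3S)-7,8-bis[(tert-butyldimethylsilyl)oxy]-6-methoxy-1-(3,4,5-trimethoxyphenyl)-1,2,3,4-tetrahydronaphthalene-2,3-dicarboxylate F2. LiAlH4 in THF at 0 °C should then reduce the ester groups to give [(1S,2S,3S)-7,8-bis[(tert-butyldimethylsilyl)oxy]-6-methoxy-1-(3,4,5-trimethoxyphenyl)-1,2,3,4-tetrahydronaphthalene-2,3-diyl]dimethanol F3. HF·pyridine in THF under argon removes the silyl ethers and returns to the route at 18.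

**Further compounds**

F1 | step 7 | 1-hydroxy-5-methoxy-6,7-(diphenylmethylenedioxy)-1-(3,4,5-trimethoxyphenyl)-1,3-dihydro-2-benzothiophene 2,2-dioxide (racemic) | COc1cc2c(c3OC(c4ccccc4)(c4ccccc4)Oc13)C(O)(c1cc(OC)c(OC)c(OC)c1)S(=O)(=O)C2
F0 | step 8 | none | none
F2 | step 9 | bis[(2R)-1-methoxy-1-oxopropan-2-yl] (1S,2S,3S)-7,8-bis[(tert-butyldimethylsilyl)oxy]-6-methoxy-1-(3,4,5-trimethoxyphenyl)-1,2,3,4-tetrahydronaphthalene-2,3-dicarboxylate | COc1cc2c(c(O[Si](C)(C)C(C)(C)C)c1O[Si](C)(C)C(C)(C)C)[C@H](c1cc(OC)c(OC)c(OC)c1)[C@H](C(=O)O[C@H](C)C(=O)OC)[C@@H](C(=O)O[C@H](C)C(=O)OC)C2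
F3 | step 9 | [(1S,2S,3S)-7,8-bis[(tert-butyldimethylsilyl)oxy]-6-methoxy-1-(3,4,5-trimethoxyphenyl)-1,2,3,4-tetrahydronaphthalene-2,3-diyl]dimethanol | COc1cc2c(c(O[Si](C)(C)C(C)(C)C)c1O[Si](C)(C)C(C)(C)C)[C@H](c1cc(OC)c(OC)c(OC)c1)[C@H](CO)[C@@H](CO)C2
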